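**Retrosynthetic overview**
1. Both esters go on late. The angelate at O10 is the last step, and the veratrate at O6 is installed before ring closure.
2. Ring B (seven-membered) is formed last, by ring-closing metathesis at C8=C9 of a trans-1,2-disubstituted cyclopentane carrying a vinyl carbinol (C10) and a methallyl carbinol (C6).
3. C6–C7 comes from asymmetric methallylboration of a C5 carbaldehyde. C4 comes from isopropenyl addition to the ring ketone followed by hydrogenation. C5–C6 comes from orthoformate alkylation of a silyl dienol ether.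
4. Ring A (five-membered) is formed first, by Tsuji–Wacker oxidation and intramolecular aldol condensation of a 2,2-disubstituted pent-4-enal.
5. The quaternary C1 is set by two Fráter–Seebach alkylations. These are relayed from C10, which a ketoreductase sets on achiral ethyl 4-(benzyloxy)-3-oxobutanoate.

Numbering and assumption: positions follow carotane numbering. C1 is the quaternary fusion carbon bearing CH3, C2 and C3 are the ring A CH2 groups, C4 is the isopropyl carbinol, C5 is the fusion CH, C6 is the veratrate carbinol, C7 is CH2, C8=C9 is the alkene and C10 is the angelate carbinol. An (S)-selective ketoreductase for 1 is assumed to be found in a commercial screening panel.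

**Step 1**
Reactants: 1 ethyl 4-(benzyloxy)-3-oxobutanoate
Product: 2 ethyl (3S)-4-(benzyloxy)-3-hydroxybutanoate
Conditions: (S)-selective ketoreductase (KRED; NADPH-dependent oxidoreductase of the alcohol dehydrogenase class, EC 1.1.1), NADP+ (cat.), iPrOH (10 vol %), KH2PO4/K2HPO4 buffer pH 7.0, 30 °C
Reagents that add atoms: none
Why: Enzymatic asymmetric ketone reduction, in which the ketoreductase holds the prochiral β-keto ester in one orientation and passes the NADPH hydride (recycled by isopropanol) to a single carbonyl face, setting the first stereocentre (future C10) in >99% ee.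

**Step 2**
Reactants: 2 ethyl (3S)-4-(benzyloxy)-3-hydroxybutanoate
Product: 4 ethyl (2R)-2-[(1S)-2-(benzyloxy)-1-hydroxyethyl]pent-4-enoate, via dilithio dianion 3 (not isolated)
Conditions: LiN(iPr)2 (2.2 equiv), THF, −78 → −20 °C; allyl bromide, DMPU, −78 → −20 °C
Reagents that add atoms: allyl bromide, C=CCBr
Why: Fráter–Seebach alkylation, in which the lithium-chelated dianion is attacked on the face opposite its CH2OBn group to give the anti product and bring in the C5–C4–C3 carbons.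

**Step 3**
Reactants: 4 ethyl (2R)-2-[(1S)-2-(benzyloxy)-1-hydroxyethyl]pent-4-enoate
Product: 6 ethyl (2S)-2-[(1S)-2-(benzyloxy)-1-hydroxyethyl]-2-methylpent-4-enoate, via dilithio dianion 5 (not isolated)
Conditions: LiN(iPr)2 (2.5 equiv), THF, −78 → 0 °C; MeI, DMPU, −78 → 0 °C
Reagents that add atoms: iodomethane, CI
Why: Second Fráter–Seebach alkylation, in which re-enolisation erases the α-centre and the same chelate face control makes methyl iodide enter anti to CH2OBn, so the quaternary centre (future C1) forms with methyl anti and allyl syn to the carbinol oxygen.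

**Step 4**
Reactants: 6 ethyl (2S)-2-[(1S)-2-(benzyloxy)-1-hydroxyethyl]-2-methylpent-4-enoate
Product: 7 ethyl (2S)-2-[(1S)-2-(benzyloxy)-1-(tert-butyldimethylsilyloxy)ethyl]-2-methylpent-4-enoate
Conditions: TBSOTf, 2,6-lutidine, CH2Cl2, 0 °C → rt
Reagents that add atoms: tert-butyldimethylsilyl triflate, CC(C)(C)[Si](C)(C)OS(=O)(=O)C(F)(F)F
Why: Silyl ether formation with the reactive triflate protects the hindered carbinol and builds the bulky arm that later shields one ring face, touching no stereocentre.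

**Step 5**
Reactants: 7 ethyl (2S)-2-[(1S)-2-(benzyloxy)-1-(tert-butyldimethylsilyloxy)ethyl]-2-methylpent-4-enoate
Product: 8 (2R)-2-[(1S)-2-(benzyloxy)-1-(tert-butyldimethylsilyloxy)ethyl]-2-methylpent-4-en-1-ol
Conditions: iBu2AlH (3 equiv), CH2Cl2, −78 → 0 °C; aq. potassium sodium tartrate
Reagents that add atoms: none
Why: Hydride reduction of the ester to the primary alcohol leaves the alkene, benzyl ether and silyl ether intact, and the descriptor at C1 changes only through CIP priorities.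

**Step 6**
Reactants: 8 (2R)-2-[(1S)-2-(benzyloxy)-1-(tert-butyldimethylsilyloxy)ethyl]-2-methylpent-4-en-1-ol
Product: 9 (2S)-2-[(1S)-2-(benzyloxy)-1-(tert-butyldimethylsilyloxy)ethyl]-2-methylpent-4-enal
Conditions: Dess–Martin periodinane, CH2Cl2, rt
Reagents that add atoms: none
Why: Dess–Martin oxidation stops at the aldehyde, which has no α-hydrogen and therefore cannot epimerise or self-condense.

**Step 7**
Reactants: 9 (2S)-2-[(1S)-2-(benzyloxy)-1-(tert-butyldimethylsilyloxy)ethyl]-2-methylpent-4-enal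
Product: 10 (2S)-2-[(1S)-2-(benzyloxy)-1-(tert-butyldimethylsilyloxy)ethyl]-2-methyl-4-oxopentanal
Conditions: PdCl2 (10 mol %), CuCl (1 equiv), O2 (1 atm), DMF/H2O 7:1, rt
Reagents that add atoms: water, O
Why: Tsuji–Wacker oxidation, in which divalent palladium activates the only alkene for Markovnikov attack of water to give the methyl ketone while CuCl/O2 reoxidise zerovalent palladium.

**Step 8**
Reactants: 10 (2S)-2-[(1S)-2-(benzyloxy)-1-(tert-butyldimethylsilyloxy)ethyl]-2-methyl-4-oxopentanal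
Product: 12 (4R)-4-[(1S)-2-(benzyloxy)-1-(tert-butyldimethylsilyloxy)ethyl]-4-methylcyclopent-2-en-1-one, via aldol adduct 11 (not isolated)
Conditions: KOH (0.2 equiv), MeOH/THF, rt → 40 °C
Reagents that add atoms: none
Why: Intramolecular aldol condensation of the 1,4-keto aldehyde, in which only the methyl-side enolate can reach the non-enolisable aldehyde through a five-membered ring, and loss of water gives ring A without touching C1 or C10.

**Step 9**
Reactants: 12 (4R)-4-[(1S)-2-(benzyloxy)-1-(tert-butyldimethylsilyloxy)ethyl]-4-methylcyclopent-2-en-1-one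
Product: 14 (5S)-5-[(1S)-2-(benzyloxy)-1-(tert-butyldimethylsilyloxy)ethyl]-5-methyl-2-(trimethylsilyloxy)cyclopenta-1,3-diene, via lithium dienolate 13 (not isolated)
Conditions: LiN(iPr)2, THF, −78 °C; Me3SiCl, −78 → 0 °C
Reagents that add atoms: chlorotrimethylsilane, C[Si](C)(C)Cl
Why: Kinetic α′-deprotonation and O-silylation give a single cross-conjugated silyl dienol ether, because C5 is the only enolisable position (the γ-carbon is quaternary).

**Step 10**
Reactants: 14 (5S)-5-[(1S)-2-(benzyloxy)-1-(tert-butyldimethylsilyloxy)ethyl]-5-methyl-2-(trimethylsilyloxy)cyclopenta-1,3-diene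
Product: 15 (4S,5S)-4-[(1S)-2-(benzyloxy)-1-(tert-butyldimethylsilyloxy)ethyl]-5-(dimethoxymethyl)-4-methylcyclopent-2-en-1-one
Conditions: HC(OMe)3, Me3SiOTf (10 mol %), CH2Cl2, −78 °C
Reagents that add atoms: trimethyl orthoformate, COC(OC)OC
Why: Mukaiyama-type alkylation by the dimethoxycarbenium ion, which adds to C5 anti to the bulky silyloxy arm (syn to the methyl group) and so sets C5 in the trans arrangement that is also thermodynamically preferred.

**Step 11**
Reactants: 15 (4S,5S)-4-[(1S)-2-(benzyloxy)-1-(tert-butyldimethylsilyloxy)ethyl]-5-(dimethoxymethyl)-4-methylcyclopent-2-en-1-one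
Product: 16 (2S,3S)-3-[(1S)-2-(benzyloxy)-1-(tert-butyldimethylsilyloxy)ethyl]-2-(dimethoxymethyl)-3-methylcyclopentan-1-one
Conditions: H2 (1 atm), Pd/C, pyridine (0.5 equiv), EtOAc, rt
Reagents that add atoms: none
Why: Catalytic hydrogenation of the enone C=C, in which pyridine poisons Pd/C towards benzyl ether hydrogenolysis and no stereocentre is formed.

**Step 12**
Reactants: 16 (2S,3S)-3-[(1S)-2-(benzyloxy)-1-(tert-butyldimethylsilyloxy)ethyl]-2-(dimethoxymethyl)-3-methylcyclopentan-1-one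
Product: 17 (1S,2R,3S)-3-[(1S)-2-(benzyloxy)-1-(tert-butyldimethylsilyloxy)ethyl]-2-(dimethoxymethyl)-3-methyl-1-(prop-1-en-2-yl)cyclopentan-1-ol
Conditions: CeCl3 (anhydrous), isopropenylmagnesium bromide, THF, −78 → 0 °C
Reagents that add atoms: isopropenylmagnesium bromide, CC(=C)[Mg]Br
Why: Organocerium 1,2-addition suppresses enolisation, and the small sp2 nucleophile attacks the α-face, anti to the adjacent C5 acetal arm and to the pseudoaxial C1 methyl, which sets C4 with a β-hydroxyl.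

**Step 13**
Reactants: 17 (1S,2R,3S)-3-[(1S)-2-(benzyloxy)-1-(tert-butyldimethylsilyloxy)ethyl]-2-(dimethoxymethyl)-3-methyl-1-(prop-1-en-2-yl)cyclopentan-1-ol
Product: 18 (1R,2R,3S)-3-[(1S)-1-(tert-butyldimethylsilyloxy)-2-hydroxyethyl]-2-(dimethoxymethyl)-3-methyl-1-(propan-2-yl)cyclopentan-1-ol
Conditions: H2 (3 atm), Pd(OH)2/C, EtOAc/MeOH, rt
Reagents that add atoms: none
Why: One catalytic hydrogenation saturates isopropenyl to isopropyl and hydrogenolyses the benzyl ether before any alkene that must survive is present, and the descriptor at C4 changes only through CIP priorities.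

**Step 14**
Reactants: 18 (1R,2R,3S)-3-[(1S)-1-(tert-butyldimethylsilyloxy)-2-hydroxyethyl]-2-(dimethoxymethyl)-3-methyl-1-(propan-2-yl)cyclopentan-1-ol
Product: 19 (2S)-2-(tert-butyldimethylsilyloxy)-2-[(1S,2R,3R)-2-(dimethoxymethyl)-3-hydroxy-1-methyl-3-(propan-2-yl)cyclopentyl]acetaldehyde
Conditions: Dess–Martin periodinane, NaHCO3, CH2Cl2, 0 °C → rt
Reagents that add atoms: none
Why: Buffered Dess–Martin oxidation converts the only oxidisable (primary) alcohol into the aldehyde under neutral conditions that spare the acetal, the tertiary alcohol and the C10 centre.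

**Step 15**
Reactants: 19 (2S)-2-(tert-butyldimethylsilyloxy)-2-[(1S,2R,3R)-2-(dimethoxymethyl)-3-hydroxy-1-methyl-3-(propan-2-yl)cyclopentyl]acetaldehyde
Product: 20 (1R,2R,3S)-3-[(1R)-1-(tert-butyldimethylsilyloxy)prop-2-en-1-yl]-2-(dimethoxymethyl)-3-methyl-1-(propan-2-yl)cyclopentan-1-ol
Conditions: Ph3PCH3Br, KN(SiMe3)2, THF, 0 °C; then 19, −78 → 0 °C
Reagents that add atoms: methyltriphenylphosphonium bromide, C[P+](c1ccccc1)(c1ccccc1)c1ccccc1.[Br-]
Why: Wittig methylenation of the aldehyde is faster than deprotonation of the hindered neopentyl C10–H, so the vinyl group (C9) is installed without epimerisation.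

**Step 16**
Reactants: 20 (1R,2R,3S)-3-[(1R)-1-(tert-butyldimethylsilyloxy)prop-2-en-1-yl]-2-(dimethoxymethyl)-3-methyl-1-(propan-2-yl)cyclopentan-1-ol
Product: 21 (1R,2S,5R)-2-[(1R)-1-(tert-butyldimethylsilyloxy)prop-2-en-1-yl]-5-hydroxy-2-methyl-5-(propan-2-yl)cyclopentane-1-carbaldehyde
Conditions: PPTS (0.2 equiv), acetone/H2O 10:1, 40 °C
Reagents that add atoms: water, O
Why: Mild acid-catalysed acetal hydrolysis frees the C6 aldehyde while the hindered silyl ether survives, and C5 stays in its preferred configuration trans to the large arm.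

**Step 17**
Reactants: 21 (1R,2S,5R)-2-[(1R)-1-(tert-butyldimethylsilyloxy)prop-2-en-1-yl]-5-hydroxy-2-methyl-5-(propan-2-yl)cyclopentane-1-carbaldehyde
Product: 23 (1R,2S,3S)-3-[(1R)-1-(tert-butyldimethylsilyloxy)prop-2-en-1-yl]-2-[(1S)-1-hydroxy-3-methylbut-3-en-1-yl]-3-methyl-1-(propan-2-yl)cyclopentan-1-ol, via diisopinocampheylborinate 22 (not isolated)
Conditions: (−)-Ipc2BOMe, methallylmagnesium chloride, Et2O, −78 °C → rt; 21, −78 °C, 3 h; NaOH, H2O2, 0 °C → rt
Reagents that add atoms: methallylmagnesium chloride, C=C(C)C[Mg]Cl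
Why: Brown asymmetric methallylboration, in which the closed chair transition state of the (+)-α-pinene-derived borane delivers the methallyl group to the Si face of the aldehyde under reagent control, setting C6 as S and bringing in C7, C8 and the C8 methyl.

**Step 18**
Reactants: 23 (1R,2S,3S)-3-[(1R)-1-(tert-butyldimethylsilyloxy)prop-2-en-1-yl]-2-[(1S)-1-hydroxy-3-methylbut-3-en-1-yl]-3-methyl-1-(propan-2-yl)cyclopentan-1-ol; 24 3,4-dimethoxybenzoyl chloride
Product: 25 (1S)-1-[(1S,2R,5S)-5-[(1R)-1-(tert-butyldimethylsilyloxy)prop-2-en-1-yl]-2-hydroxy-5-methyl-2-(propan-2-yl)cyclopentyl]-3-methylbut-3-en-1-yl 3,4-dimethoxybenzoate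
Conditions: DMAP, Et3N, CH2Cl2, rt
Reagents that add atoms: none
Why: DMAP-catalysed acylation reaches only the secondary C6 hydroxyl, because the C4 hydroxyl is tertiary and O10 is silylated, and it proceeds with retention at C6.

**Step 19**
Reactants: 25 (1S)-1-[(1S,2R,5S)-5-[(1R)-1-(tert-butyldimethylsilyloxy)prop-2-en-1-yl]-2-hydroxy-5-methyl-2-(propan-2-yl)cyclopentyl]-3-methylbut-3-en-1-yl 3,4-dimethoxybenzoate
Product: 26 (1S)-1-[(1S,2R,5S)-2-hydroxy-5-[(1R)-1-hydroxyprop-2-en-1-yl]-5-methyl-2-(propan-2-yl)cyclopentyl]-3-methylbut-3-en-1-yl 3,4-dimethoxybenzoate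
Conditions: HF·pyridine, pyridine, THF, 0 °C → rt
Reagents that add atoms: none
Why: Buffered fluoride desilylation cleaves the Si–O bond without basic conditions, so the aryl ester neither migrates nor hydrolyses and C10 is untouched.

**Step 20**
Reactants: 26 (1S)-1-[(1S,2R,5S)-2-hydroxy-5-[(1R)-1-hydroxyprop-2-en-1-yl]-5-methyl-2-(propan-2-yl)cyclopentyl]-3-methylbut-3-en-1-yl 3,4-dimethoxybenzoate
Product: 27 (3R,3aS,4S,8R,8aS)-3,8-dihydroxy-6,8a-dimethyl-3-(propan-2-yl)-1,2,3,3a,4,5,8,8a-octahydroazulen-4-yl 3,4-dimethoxybenzoate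
Conditions: second-generation Hoveyda–Grubbs catalyst RuCl2(H2IMes)(=CH-C6H4-2-OiPr) (10 mol %), 1,4-benzoquinone (20 mol %), toluene (2 mM), 80 °C
Reagents that add atoms: none
Why: Ring-closing metathesis, in which the catalyst loads on the vinyl group (helped by the free allylic hydroxyl) and closes onto the 1,1-disubstituted alkene to give the ring-constrained trisubstituted C8=C9 alkene of trans-fused ring B with loss of ethylene and no change at any stereocentre.

**Step 21**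
Reactants: 27 (3R,3aS,4S,8R,8aS)-3,8-dihydroxy-6,8a-dimethyl-3-(propan-2-yl)-1,2,3,3a,4,5,8,8a-octahydroazulen-4-yl 3,4-dimethoxybenzoate; 28 angelic acid [(2Z)-2-methylbut-2-enoic acid]
Product: 30 (3R,3aS,4S,8R,8aS)-3-hydroxy-6,8a-dimethyl-8-{[(2Z)-2-methylbut-2-enoyl]oxy}-3-(propan-2-yl)-1,2,3,3a,4,5,8,8a-octahydroazulen-4-yl 3,4-dimethoxybenzoate, via mixed anhydride 29 (not isolated)
Conditions: 28, 2,4,6-trichlorobenzoyl chloride, Et3N, toluene, rt, 2 h; then 27, 80 °C
Reagents that add atoms: none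
Why: Yamaguchi-type mixed-anhydride esterification run without a nucleophilic catalyst acylates the only free secondary hydroxyl (the tertiary C4 hydroxyl is inert) with retention at C10 and without Z to E isomerisation of the angeloyl group.

**Compound list**
1 | ethyl 4-(benzyloxy)-3-oxobutanoate | CCOC(=O)CC(=O)COCc1ccccc1 | starting material
2 | ethyl (3S)-4-(benzyloxy)-3-hydroxybutanoate | CCOC(=O)C[C@H](O)COCc1ccccc1 | intermediate
3 | dilithio dianion of 2 (chelated enolate alkoxide) | CCO/C(O[Li])=C/[C@H](O[Li])COCc1ccccc1 | intermediate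
4 | ethyl (2R)-2-[(1S)-2-(benzyloxy)-1-hydroxyethyl]pent-4-enoate | CCOC(=O)[C@H](CC=C)[C@H](O)COCc1ccccc1 | intermediate
5 | dilithio dianion of 4 (chelated enolate alkoxide) | CCO/C(O[Li])=C(CC=C)/[C@H](O[Li])COCc1ccccc1 | intermediate
6 | ethyl (2S)-2-[(1S)-2-(benzyloxy)-1-hydroxyethyl]-2-methylpent-4-enoate | CCOC(=O)[C@@](C)(CC=C)[C@H](O)COCc1ccccc1 | intermediate
7 | ethyl (2S)-2-[(1S)-2-(benzyloxy)-1-(tert-butyldimethylsilyloxy)ethyl]-2-methylpent-4-enoate | CCOC(=O)[C@@](C)(CC=C)[C@H](O[Si](C)(C)C(C)(C)C)COCc1ccccc1 | intermediate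
8 | (2R)-2-[(1S)-2-(benzyloxy)-1-(tert-butyldimethylsilyloxy)ethyl]-2-methylpent-4-en-1-ol | OC[C@@](C)(CC=C)[C@H](O[Si](C)(C)C(C)(C)C)COCc1ccccc1 | intermediate
9 | (2S)-2-[(1S)-2-(benzyloxy)-1-(tert-butyldimethylsilyloxy)ethyl]-2-methylpent-4-enal | O=C[C@@](C)(CC=C)[C@H](O[Si](C)(C)C(C)(C)C)COCc1ccccc1 | intermediate
10 | (2S)-2-[(1S)-2-(benzyloxy)-1-(tert-butyldimethylsilyloxy)ethyl]-2-methyl-4-oxopentanal | O=C[C@@](C)(CC(C)=O)[C@H](O[Si](C)(C)C(C)(C)C)COCc1ccccc1 | intermediate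
11 | (4R)-4-[(1S)-2-(benzyloxy)-1-(tert-butyldimethylsilyloxy)ethyl]-3-hydroxy-4-methylcyclopentan-1-one (both C3 epimers) | O=C1CC(O)[C@@](C)(C1)[C@H](O[Si](C)(C)C(C)(C)C)COCc2ccccc2 | intermediate
12 | (4R)-4-[(1S)-2-(benzyloxy)-1-(tert-butyldimethylsilyloxy)ethyl]-4-methylcyclopent-2-en-1-one | O=C1C=C[C@@](C)(C1)[C@H](O[Si](C)(C)C(C)(C)C)COCc2ccccc2 | intermediate
13 | lithium dienolate of 12 | [Li]OC1=C[C@](C)(C=C1)[C@H](O[Si](C)(C)C(C)(C)C)COCc2ccccc2 | intermediate
14 | (5S)-5-[(1S)-2-(benzyloxy)-1-(tert-butyldimethylsilyloxy)ethyl]-5-methyl-2-(trimethylsilyloxy)cyclopenta-1,3-diene | C[Si](C)(C)OC1=C[C@](C)(C=C1)[C@H](O[Si](C)(C)C(C)(C)C)COCc2ccccc2 | intermediate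
15 | (4S,5S)-4-[(1S)-2-(benzyloxy)-1-(tert-butyldimethylsilyloxy)ethyl]-5-(dimethoxymethyl)-4-methylcyclopent-2-en-1-one | O=C1C=C[C@](C)([C@H](O[Si](C)(C)C(C)(C)C)COCc2ccccc2)[C@H]1C(OC)OC | intermediate
16 | (2S,3S)-3-[(1S)-2-(benzyloxy)-1-(tert-butyldimethylsilyloxy)ethyl]-2-(dimethoxymethyl)-3-methylcyclopentan-1-one | O=C1CC[C@](C)([C@H](O[Si](C)(C)C(C)(C)C)COCc2ccccc2)[C@H]1C(OC)OC | intermediate
17 | (1S,2R,3S)-3-[(1S)-2-(benzyloxy)-1-(tert-butyldimethylsilyloxy)ethyl]-2-(dimethoxymethyl)-3-methyl-1-(prop-1-en-2-yl)cyclopentan-1-ol | COC(OC)[C@@H]1[C@](C)(CC[C@@]1(O)C(C)=C)[C@H](O[Si](C)(C)C(C)(C)C)COCc2ccccc2 | intermediate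
18 | (1R,2R,3S)-3-[(1S)-1-(tert-butyldimethylsilyloxy)-2-hydroxyethyl]-2-(dimethoxymethyl)-3-methyl-1-(propan-2-yl)cyclopentan-1-ol | COC(OC)[C@@H]1[C@](C)(CC[C@@]1(O)C(C)C)[C@H](O[Si](C)(C)C(C)(C)C)CO | intermediate
19 | (2S)-2-(tert-butyldimethylsilyloxy)-2-[(1S,2R,3R)-2-(dimethoxymethyl)-3-hydroxy-1-methyl-3-(propan-2-yl)cyclopentyl]acetaldehyde | COC(OC)[C@@H]1[C@](C)(CC[C@@]1(O)C(C)C)[C@H](O[Si](C)(C)C(C)(C)C)C=O | intermediate
20 | (1R,2R,3S)-3-[(1R)-1-(tert-butyldimethylsilyloxy)prop-2-en-1-yl]-2-(dimethoxymethyl)-3-methyl-1-(propan-2-yl)cyclopentan-1-ol | COC(OC)[C@@H]1[C@](C)(CC[C@@]1(O)C(C)C)[C@H](O[Si](C)(C)C(C)(C)C)C=C | intermediate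
21 | (1R,2S,5R)-2-[(1R)-1-(tert-butyldimethylsilyloxy)prop-2-en-1-yl]-5-hydroxy-2-methyl-5-(propan-2-yl)cyclopentane-1-carbaldehyde | O=C[C@@H]1[C@](C)(CC[C@@]1(O)C(C)C)[C@H](O[Si](C)(C)C(C)(C)C)C=C | intermediate
22 | O6-diisopinocampheylborinate of 23 | C=C(C)C[C@H](OB([C@@H]3C[C@@H]4C[C@H]([C@H]3C)C4(C)C)[C@@H]3C[C@@H]4C[C@H]([C@H]3C)C4(C)C)[C@@H]1[C@](C)(CC[C@@]1(O)C(C)C)[C@H](O[Si](C)(C)C(C)(C)C)C=C | intermediate
23 | (1R,2S,3S)-3-[(1R)-1-(tert-butyldimethylsilyloxy)prop-2-en-1-yl]-2-[(1S)-1-hydroxy-3-methylbut-3-en-1-yl]-3-methyl-1-(propan-2-yl)cyclopentan-1-ol | C=C(C)C[C@H](O)[C@@H]1[C@](C)(CC[C@@]1(O)C(C)C)[C@H](O[Si](C)(C)C(C)(C)C)C=C | intermediate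
24 | 3,4-dimethoxybenzoyl chloride | COc1ccc(cc1OC)C(=O)Cl | starting material
25 | (1S)-1-[(1S,2R,5S)-5-[(1R)-1-(tert-butyldimethylsilyloxy)prop-2-en-1-yl]-2-hydroxy-5-methyl-2-(propan-2-yl)cyclopentyl]-3-methylbut-3-en-1-yl 3,4-dimethoxybenzoate | C=C(C)C[C@H](OC(=O)c1ccc(OC)c(OC)c1)[C@@H]2[C@](C)(CC[C@@]2(O)C(C)C)[C@H](O[Si](C)(C)C(C)(C)C)C=C | intermediate
26 | (1S)-1-[(1S,2R,5S)-2-hydroxy-5-[(1R)-1-hydroxyprop-2-en-1-yl]-5-methyl-2-(propan-2-yl)cyclopentyl]-3-methylbut-3-en-1-yl 3,4-dimethoxybenzoate | C=C(C)C[C@H](OC(=O)c1ccc(OC)c(OC)c1)[C@@H]2[C@](C)(CC[C@@]2(O)C(C)C)[C@H](O)C=C | intermediate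
27 | (3R,3aS,4S,8R,8aS)-3,8-dihydroxy-6,8a-dimethyl-3-(propan-2-yl)-1,2,3,3a,4,5,8,8a-octahydroazulen-4-yl 3,4-dimethoxybenzoate | O[C@@H]1C=C(C)C[C@H](OC(=O)c2ccc(OC)c(OC)c2)[C@@H]2[C@]1(C)CC[C@@]2(O)C(C)C | intermediate
28 | angelic acid, (2Z)-2-methylbut-2-enoic acid | C/C=C(/C)C(=O)O | starting material
29 | (2Z)-2-methylbut-2-enoic 2,4,6-trichlorobenzoic anhydride | C/C=C(/C)C(=O)OC(=O)c1c(Cl)cc(Cl)cc1Cl | intermediate
30 | (3R,3aS,4S,8R,8aS)-3-hydroxy-6,8a-dimethyl-8-{[(2Z)-2-methylbut-2-enoyl]oxy}-3-(propan-2-yl)-1,2,3,3a,4,5,8,8a-octahydroazulen-4-yl 3,4-dimethoxybenzoate (CNP0142353.1) | C/C=C(/C)C(=O)O[C@@H]1C=C(C)C[C@H](OC(=O)c2ccc(OC)c(OC)c2)[C@@H]2[C@]1(C)CC[C@@]2(O)C(C)C | target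

**Totals**
Total step count: 21. Longest linear sequence: 21 steps (1 → 30). Compounds 24 and 28 are bought and enter directly.

**Three steps most likely to fail**

**Step 3.** The risks are slow enolisation of the α-branched dianion, incomplete methylation and eroded diastereoselectivity at the quaternary centre.
- The fallback moves the alkylation into a rigid ring (self-regeneration of stereocentres) and sets out from 4.
- LiOH in THF/H2O gives (2R)-2-[(1S)-2-(benzyloxy)-1-hydroxyethyl]pent-4-enoic acid F1.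
- Pivalaldehyde with catalytic p-TsOH and removal of water gives the cis acetal (2R,5R,6S)-6-[(benzyloxy)methyl]-2-tert-butyl-5-(prop-2-en-1-yl)-1,3-dioxan-4-one F2.
- LiN(iPr)2 then MeI at −78 °C methylates the flat ring enolate on the face opposite the tert-butyl and benzyloxymethyl groups. This gives (2R,5S,6S)-6-[(benzyloxy)methyl]-2-tert-butyl-5-methyl-5-(prop-2-en-1-yl)-1,3-dioxan-4-one F3.
- Ethanol with catalytic H2SO4 opens the acetal ester, and the sequence comes back to the route at 6.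

**Step 17.** The aldehyde is hindered and is a β-hydroxy aldehyde. The chiral borane may also be mismatched with the substrate.
- The fallback sets C6 by an organocatalytic aldol and adds the terminal carbon afterwards. It sets out from 21.
- D-proline (30 mol %) in acetone/DMSO at rt adds acetone through its enamine to the Si face of the α-branched aldehyde. This gives (4S)-4-hydroxy-4-[(1S,2R,5S)-5-[(1R)-1-(tert-butyldimethylsilyloxy)prop-2-en-1-yl]-2-hydroxy-5-methyl-2-(propan-2-yl)cyclopentyl]butan-2-one F4.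
- Non-basic methylenation of the methyl ketone with excess Cp2TiMe2 in toluene at 70 °C avoids retro-aldol cleavage, and the sequence comes back to the route at 23.

**Step 21.** O10 is a neopentyl allylic hydroxyl, so acylation by the α-branched angeloyl donor may be very slow, and forcing it risks isomerisation to the tiglate.
- The fallback builds the Z-alkene on the molecule and sets out from 27.
- The slim acid 2-[bis(2,2,2-trifluoroethoxy)phosphoryl]propanoic acid with EDC and DMAP gives (3R,3aS,4S,8R,8aS)-8-({2-[bis(2,2,2-trifluoroethoxy)phosphoryl]propanoyl}oxy)-3-hydroxy-6,8a-dimethyl-3-(propan-2-yl)-1,2,3,3a,4,5,8,8a-octahydroazulen-4-yl 3,4-dimethoxybenzoate F5.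
- Still–Gennari olefination with KN(SiMe3)2, 18-crown-6 and acetaldehyde in THF at −78 °C forms the (Z)-2-methylbut-2-enoate, and the sequence comes back to the route at 30.

**Further compounds**
F1 | step 3 | (2R)-2-[(1S)-2-(benzyloxy)-1-hydroxyethyl]pent-4-enoic acid | OC(=O)[C@H](CC=C)[C@H](O)COCc1ccccc1
F2 | step 3 | (2R,5R,6S)-6-[(benzyloxy)methyl]-2-tert-butyl-5-(prop-2-en-1-yl)-1,3-dioxan-4-one | O=C1O[C@H](C(C)(C)C)O[C@H](COCc2ccccc2)[C@H]1CC=C
F3 | step 3 | (2R,5S,6S)-6-[(benzyloxy)methyl]-2-tert-butyl-5-methyl-5-(prop-2-en-1-yl)-1,3-dioxan-4-one | O=C1O[C@H](C(C)(C)C)O[C@H](COCc2ccccc2)[C@]1(C)CC=C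
F4 | step 17 | (4S)-4-hydroxy-4-[(1S,2R,5S)-5-[(1R)-1-(tert-butyldimethylsilyloxy)prop-2-en-1-yl]-2-hydroxy-5-methyl-2-(propan-2-yl)cyclopentyl]butan-2-one | CC(=O)C[C@H](O)[C@@H]1[C@](C)(CC[C@@]1(O)C(C)C)[C@H](O[Si](C)(C)C(C)(C)C)C=C
F5 | step 21 | (3R,3aS,4S,8R,8aS)-8-({2-[bis(2,2,2-trifluoroethoxy)phosphoryl]propanoyl}oxy)-3-hydroxy-6,8a-dimethyl-3-(propan-2-yl)-1,2,3,3a,4,5,8,8a-octahydroazulen-4-yl 3,4-dimethoxybenzoate | CC(C(=O)O[C@@H]1C=C(C)C[C@H](OC(=O)c2ccc(OC)c(OC)c2)[C@@H]2[C@]1(C)CC[C@@]2(O)C(C)C)P(=O)(OCC(F)(F)F)OCC(F)(F)F
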